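**Retrosynthetic overview**
1. The target comes from a protected macrocyclic triol by C5 angeloylation, desilylation and chemoselective allylic oxidation at C3.
2. Key disconnection C6–C7: a samarium ketyl radical from a C6 aldehyde adds intramolecularly to C7 of a C8-bound butenolide carrying a C13 acetate. One step closes the ten-membered ring, sets C6 and C7 and unveils the α-methylene lactone.
3. The seco-aldehyde comes from a C3–C4 Nozaki–Hiyama–Kishi union of a butenolide aldehyde (C1–C3, C7–C14) with a 2-bromoallyl PMB ether (C4–C6, C15); the C1/C10 oxirane is set by Shi epoxidation of the acyclic E-olefin.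
4. The butenolide arises by ring-closing metathesis of a 2-(acetoxymethyl)acrylate; its chain comes from carboalumination/oxirane opening of (R)-hex-1-en-5-yn-3-ol (vinyloxirane + acetylide); the bromoallyl ether comes from (S)-but-3-ene-1,2-diol.
5. Ring order: butenolide (metathesis), then oxirane (Shi), then ten-membered carbocycle (radical macrocyclisation).

Assumption: germacrane numbering is used (ring C1–C10, lactone C11–C13 closed on O–C8, C14 = methyl on C10, C15 = methylene on C4), so the target is the (1R,5S,6R,7R,8R,10R) isomer; the C3 carbinol made in step 9 is carried as an epimer mixture because C3 ends as the ketone.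

**Route**

Step 1
Reactants: 1 (2S)-2-ethenyloxirane; 2 lithium acetylide ethylenediamine complex
Product: 3 (3R)-hex-1-en-5-yn-3-ol
Conditions: LiC≡CH·H2NCH2CH2NH2 (1.5 equiv), DMSO, 15 °C → rt; then H2O
Reagents that add atoms: none
Why: SN2 opening of the vinyl epoxide at its unsubstituted carbon by the hard acetylide (no Lewis acid, so allylic and SN2′ attack are disfavoured) leaves the carbinol centre untouched, the descriptor changing from S to R only through CIP priorities.

Step 2
Reactants: 3 (3R)-hex-1-en-5-yn-3-ol; 4 oxirane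
Product: 6 (3R,5E)-5-methylocta-1,5-diene-3,8-diol, via alkenylalane 5 (not isolated)
Conditions: Me3Al (4 equiv), Cp2ZrCl2 (0.3 equiv), CH2Cl2, 0 °C → rt; volatiles removed; n-BuLi (2.2 equiv), THF/hexane, −78 °C; 4 (5 equiv), −78 → 0 °C; aq. HCl
Reagents that add atoms: trimethylaluminium, C[Al](C)C
Why: Negishi zirconium-catalysed syn-methylalumination puts methyl on the internal and aluminium on the terminal alkyne carbon (E-trisubstituted olefin), and the derived alkenylalanate opens oxirane with retention of olefin geometry.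

Step 3
Reactants: 6 (3R,5E)-5-methylocta-1,5-diene-3,8-diol
Product: 7 (3E,6R)-6-hydroxy-4-methylocta-3,7-dienal
Conditions: TEMPO (0.1 equiv), PhI(OAc)2 (1.1 equiv), CH2Cl2, rt
Reagents that add atoms: none
Why: Oxoammonium (TEMPO) oxidation is selective for the primary over the secondary allylic alcohol and stops at the aldehyde under non-basic conditions that do not conjugate the β,γ-olefin.

Step 4
Reactants: 7 (3E,6R)-6-hydroxy-4-methylocta-3,7-dienal; 8 2-(bromomethyl)prop-2-enoic acid
Product: 10 (3R,5E)-5-methyl-8-oxoocta-1,5-dien-3-yl 2-(acetoxymethyl)prop-2-enoate, via bromomethyl acrylate ester 9 (not isolated)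
Conditions: 8 (1.3 equiv), DCC, DMAP (5 mol %), CH2Cl2, −10 °C; then KOAc (3 equiv), 18-crown-6 (cat.), MeCN, rt
Reagents that add atoms: potassium acetate, CC(=O)[O-].[K+]
Why: Steglich esterification of the secondary allylic alcohol followed by displacement of the activated allylic bromide by acetate (SN2 and SN2′ give the same product) installs the future C13 leaving group without touching the stereocentre.

Step 5
Reactants: 10 (3R,5E)-5-methyl-8-oxoocta-1,5-dien-3-yl 2-(acetoxymethyl)prop-2-enoate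
Product: 11 {(5R)-5-[(2E)-2-methyl-5-oxopent-2-en-1-yl]-2-oxo-2,5-dihydrofuran-3-yl}methyl acetate
Conditions: second-generation Grubbs catalyst RuCl2(=CHPh)(PCy3)(H2IMes) (5 mol %), CH2Cl2 (5 mM), 40 °C
Reagents that add atoms: none
Why: Ring-closing metathesis between the vinyl group and the 1,1-disubstituted acrylate forms the five-membered butenolide with loss of ethene, the trisubstituted olefin and the aldehyde being spectators.

Step 6
Reactants: 12 (2S)-but-3-ene-1,2-diol
Product: 13 (4S)-4-ethenyl-2-(4-methoxyphenyl)-1,3-dioxolane (acetal epimers)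
Conditions: 4-MeOC6H4CH(OMe)2, PPTS (cat.), CH2Cl2, rt
Reagents that add atoms: 4-methoxybenzaldehyde dimethyl acetal, COC(OC)c1ccc(OC)cc1
Why: Acid-catalysed transacetalisation ties up the 1,2-diol as a p-methoxybenzylidene acetal, whose acetal-carbon epimers are inconsequential.

Step 7
Reactants: 13 (4S)-4-ethenyl-2-(4-methoxyphenyl)-1,3-dioxolane
Product: 15 (4R)-4-(1-bromoethenyl)-2-(4-methoxyphenyl)-1,3-dioxolane, via vicinal dibromide 14 (not isolated)
Conditions: Br2, CH2Cl2, −78 °C; then DBU (2 equiv), DMF, 60 °C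
Reagents that add atoms: bromine, BrBr
Why: Bromine addition then DBU dehydrobromination, directed by the adjacent oxygen-bearing carbon to remove the internal C–H and the primary bromide, gives the 2-bromo-1-alkene regioselectively without touching the future C5 centre.

Step 8
Reactants: 15 (4R)-4-(1-bromoethenyl)-2-(4-methoxyphenyl)-1,3-dioxolane
Product: 16 (2R)-3-bromo-2-[(4-methoxybenzyl)oxy]but-3-en-1-ol
Conditions: i-Bu2AlH (3 equiv), CH2Cl2, −78 → 0 °C; aq. KNaC4H4O6
Reagents that add atoms: none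
Why: i-Bu2AlH coordinates the less hindered primary acetal oxygen and reductively opens the benzylidene acetal to the secondary PMB ether and the free primary alcohol.

Step 9
Reactants: 11 {(5R)-5-[(2E)-2-methyl-5-oxopent-2-en-1-yl]-2-oxo-2,5-dihydrofuran-3-yl}methyl acetate; 16 (2R)-3-bromo-2-[(4-methoxybenzyl)oxy]but-3-en-1-ol
Product: 17 {(5R)-5-[(2E,5RS,7S)-5,8-dihydroxy-7-[(4-methoxybenzyl)oxy]-2-methyl-6-methylideneoct-2-en-1-yl]-2-oxo-2,5-dihydrofuran-3-yl}methyl acetate
Conditions: CrCl2 (6 equiv), NiCl2 (5 mol %), DMSO, rt (16 in 1.5-fold excess)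
Reagents that add atoms: none
Why: Nozaki–Hiyama–Kishi coupling, in which the nickel-catalysed alkenylchromium species (trivalent chromium) adds only to the aldehyde in the presence of lactone, allylic acetate and free hydroxyl, forms C3–C4; the C3 carbinol is formed unselectively, which does not matter.

Step 10
Reactants: 17 (the C3–C4 coupled diol)
Product: 18 {(5R)-5-({(2R,3R)-3-[(2RS,4S)-2,5-dihydroxy-4-[(4-methoxybenzyl)oxy]-3-methylidenepentyl]-2-methyloxiran-2-yl}methyl)-2-oxo-2,5-dihydrofuran-3-yl}methyl acetate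
Conditions: D-fructose-derived Shi ketone (0.3 equiv), KHSO5, K2CO3, Bu4NHSO4 (cat.), MeCN/CH2(OMe)2/aq. Na2B4O7 buffer, 0 °C
Reagents that add atoms: potassium peroxymonosulfate KHSO5, OOS(=O)(=O)[O-].[K+]
Why: Shi asymmetric epoxidation, in which the chiral dioxirane attacks the electron-rich E-trisubstituted olefin through the spiro transition state, gives the (1R,10R)-oxirane under reagent control and leaves the electron-poor butenolide and the hindered 1,1-disubstituted olefin alone.

Step 11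
Reactants: 18 (the epoxy diol)
Product: 19 3,6-bis(triethylsilyl) ether of 18 (C3–OTES and C6–OTES)
Conditions: TESCl (3 equiv), imidazole, DMAP (cat.), DMF, 0 °C → rt
Reagents that add atoms: chlorotriethylsilane, CC[Si](Cl)(CC)CC
Why: Standard imidazole-mediated silylation protects both hydroxyls under non-Lewis-acidic conditions that spare the oxirane.

Step 12
Reactants: 19 (the bis-silyl ether)
Product: 20 (2S,4RS)-5-[(2R,3R)-3-{[(2R)-4-(acetoxymethyl)-5-oxo-2,5-dihydrofuran-2-yl]methyl}-3-methyloxiran-2-yl]-2-[(4-methoxybenzyl)oxy]-3-methylidene-4-(triethylsilyloxy)pentanal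
Conditions: (COCl)2, DMSO, CH2Cl2, −78 → −40 °C; i-Pr2NEt, −78 °C; cold pH 7 work-up; used at once
Reagents that add atoms: none
Why: Under Swern conditions the primary triethylsilyl ether is cleaved and oxidised directly while the secondary one survives, and the low temperature and hindered base limit epimerisation at C5 and olefin migration.

Step 13
Reactants: 20 (the C6 aldehyde)
Product: 22 (1R,5S,6R,7S,8R,10R)-1,10-epoxy-5-[(4-methoxybenzyl)oxy]-3,6-bis(triethylsilyloxy)germacra-4(15),11(13)-dien-12,8-olide (C3 epimers), via macrocyclic C6 alcohol 21 (not isolated)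
Conditions: SmI2 (2.4 equiv, 0.1 M in THF) added over 3 h to 20 (0.5 mM) and HMPA (12 equiv) in THF, −78 °C; then TESCl (5 equiv), −78 → 0 °C
Reagents that add atoms: chlorotriethylsilane, CC[Si](Cl)(CC)CC
Why: Proposed new method: single-electron transfer from SmI2 (divalent samarium) to the aldehyde gives a C6 ketyl radical that adds 10-exo to C7 of the butenolide, the C11 radical is reduced to a trivalent samarium enolate that expels the C13 acetate (E1cB) to give the α-methylene lactone, and the alkoxide is silylated in the flask (closest known reactions: SmI2 ketyl–olefin cyclisations to medium rings and SmI2 aldehyde–acrylate/butenolide couplings); C6 is set by non-chelated Felkin–Anh approach anti to the C5–OPMB bond (HMPA-saturated samarium does not chelate), C7 by attack anti to the C8–C9 bond (trans-fused lactone), and the oxirane has removed the only olefin that could compete by 6-exo cyclisation.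

Step 14
Reactants: 22 (the protected macrocycle)
Product: 23 (1R,5S,6R,7S,8R,10R)-1,10-epoxy-5-hydroxy-3,6-bis(triethylsilyloxy)germacra-4(15),11(13)-dien-12,8-olide (C3 epimers)
Conditions: DDQ (1.5 equiv), CH2Cl2/pH 7 buffer (10:1), 0 °C
Reagents that add atoms: none
Why: DDQ oxidative cleavage of the PMB ether (benzylic oxocarbenium, hydrolysis) frees only the C5 hydroxyl, the silyl ethers, oxirane and α-methylene lactone being inert.

Step 15
Reactants: 23 (the C5 alcohol); 24 (Z)-2-methylbut-2-enoic acid (angelic acid)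
Product: 26 (1R,5S,6R,7S,8R,10R)-5-angeloyloxy-1,10-epoxy-3,6-bis(triethylsilyloxy)germacra-4(15),11(13)-dien-12,8-olide (C3 epimers), via angeloyl trichlorobenzoyl anhydride 25 (not isolated)
Conditions: 24, 2,4,6-Cl3C6H2COCl, Et3N, toluene, rt; then 23, toluene, 80 °C
Reagents that add atoms: none
Why: Yamaguchi-type acylation through the mixed anhydride without a nucleophilic catalyst esterifies the only free hydroxyl and avoids the Z-to-E isomerisation (tiglate) that DMAP-type activation causes.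

Step 16
Reactants: 26 (the silylated angelate)
Product: 27 (1R,5S,6R,7R,8R,10R)-5-angeloyloxy-1,10-epoxy-3,6-dihydroxygermacra-4(15),11(13)-dien-12,8-olide (C3 epimers)
Conditions: HF·pyridine, pyridine, THF, 0 °C → rt
Reagents that add atoms: none
Why: Buffered HF·pyridine removes both triethylsilyl ethers in a weakly acidic, non-basic medium that suppresses 1,2-acyl migration of the angelate and spares the oxirane.

Step 17
Reactants: 27 (the diol)
Product: 28 (1R,5S,6R,7R,8R,10R)-5-angeloyloxy-1,10-epoxy-6-hydroxy-3-oxogermacra-4(15),11(13)-dien-12,8-olide (target)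
Conditions: MnO2 (activated, 20 equiv), CH2Cl2, rt
Reagents that add atoms: none
Why: MnO2 oxidises only the allylic C3 alcohol (both epimers converge) to the α-methylene ketone under neutral conditions and leaves the non-allylic C6 alcohol and the β,γ-epoxide untouched.

**Compound list**
1 | (2S)-2-ethenyloxirane | C=C[C@H]1CO1 | starting material
2 | lithium acetylide ethylenediamine complex, LiC≡CH·H2NCH2CH2NH2 | [Li]C#C.NCCN | starting material
3 | (3R)-hex-1-en-5-yn-3-ol | C=C[C@H](O)CC#C | intermediate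
4 | oxirane | C1CO1 | starting material
5 | alkenylalane: dimethylaluminium alkoxide of (3R,5E)-6-(dimethylalumanyl)-5-methylhexa-1,5-dien-3-ol | C=C[C@H](O[Al](C)C)C/C(C)=C/[Al](C)C | intermediate
6 | (3R,5E)-5-methylocta-1,5-diene-3,8-diol | C=C[C@H](O)C/C(C)=C/CCO | intermediate
7 | (3E,6R)-6-hydroxy-4-methylocta-3,7-dienal | C=C[C@H](O)C/C(C)=C/CC=O | intermediate
8 | 2-(bromomethyl)prop-2-enoic acid | C=C(CBr)C(=O)O | starting material
9 | (3R,5E)-5-methyl-8-oxoocta-1,5-dien-3-yl 2-(bromomethyl)prop-2-enoate | C=C[C@H](OC(=O)C(=C)CBr)C/C(C)=C/CC=O | intermediate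
10 | (3R,5E)-5-methyl-8-oxoocta-1,5-dien-3-yl 2-(acetoxymethyl)prop-2-enoate | C=C[C@H](OC(=O)C(=C)COC(C)=O)C/C(C)=C/CC=O | intermediate
11 | {(5R)-5-[(2E)-2-methyl-5-oxopent-2-en-1-yl]-2-oxo-2,5-dihydrofuran-3-yl}methyl acetate | O=CC/C=C(C)/C[C@H]1OC(=O)C(COC(C)=O)=C1 | intermediate
12 | (2S)-but-3-ene-1,2-diol | C=C[C@H](O)CO | starting material
13 | (4S)-4-ethenyl-2-(4-methoxyphenyl)-1,3-dioxolane (acetal epimers) | C=C[C@H]1COC(c2ccc(OC)cc2)O1 | intermediate
14 | (4R)-4-(1,2-dibromoethyl)-2-(4-methoxyphenyl)-1,3-dioxolane (diastereomer mixture) | BrCC(Br)[C@H]1COC(c2ccc(OC)cc2)O1 | intermediate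
15 | (4R)-4-(1-bromoethenyl)-2-(4-methoxyphenyl)-1,3-dioxolane | C=C(Br)[C@H]1COC(c2ccc(OC)cc2)O1 | intermediate
16 | (2R)-3-bromo-2-[(4-methoxybenzyl)oxy]but-3-en-1-ol | C=C(Br)[C@H](OCc1ccc(OC)cc1)CO | intermediate
17 | {(5R)-5-[(2E,5RS,7S)-5,8-dihydroxy-7-[(4-methoxybenzyl)oxy]-2-methyl-6-methylideneoct-2-en-1-yl]-2-oxo-2,5-dihydrofuran-3-yl}methyl acetate | OC[C@@H](OCc1ccc(OC)cc1)C(=C)C(O)C/C=C(C)/C[C@H]1OC(=O)C(COC(C)=O)=C1 | intermediate
18 | {(5R)-5-({(2R,3R)-3-[(2RS,4S)-2,5-dihydroxy-4-[(4-methoxybenzyl)oxy]-3-methylidenepentyl]-2-methyloxiran-2-yl}methyl)-2-oxo-2,5-dihydrofuran-3-yl}methyl acetate | OC[C@@H](OCc1ccc(OC)cc1)C(=C)C(O)C[C@H]2O[C@]2(C)C[C@H]3OC(=O)C(COC(C)=O)=C3 | intermediate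
19 | 3,6-bis(triethylsilyl) ether of 18 (C3–OTES and C6–OTES) | CC[Si](CC)(CC)OC[C@@H](OCc1ccc(OC)cc1)C(=C)C(O[Si](CC)(CC)CC)C[C@H]2O[C@]2(C)C[C@H]3OC(=O)C(COC(C)=O)=C3 | intermediate
20 | (2S,4RS)-5-[(2R,3R)-3-{[(2R)-4-(acetoxymethyl)-5-oxo-2,5-dihydrofuran-2-yl]methyl}-3-methyloxiran-2-yl]-2-[(4-methoxybenzyl)oxy]-3-methylidene-4-(triethylsilyloxy)pentanal | O=C[C@@H](OCc1ccc(OC)cc1)C(=C)C(O[Si](CC)(CC)CC)C[C@H]2O[C@]2(C)C[C@H]3OC(=O)C(COC(C)=O)=C3 | intermediate
21 | (1R,5S,6R,7R,8R,10R)-1,10-epoxy-6-hydroxy-5-[(4-methoxybenzyl)oxy]-3-(triethylsilyloxy)germacra-4(15),11(13)-dien-12,8-olide (C3 epimers) | C=C1C(=O)O[C@@H]2C[C@@]3(C)O[C@@H]3CC(O[Si](CC)(CC)CC)C(=C)[C@H](OCc4ccc(OC)cc4)[C@H](O)[C@@H]12 | intermediate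
22 | (1R,5S,6R,7S,8R,10R)-1,10-epoxy-5-[(4-methoxybenzyl)oxy]-3,6-bis(triethylsilyloxy)germacra-4(15),11(13)-dien-12,8-olide (C3 epimers) | C=C1C(=O)O[C@@H]2C[C@@]3(C)O[C@@H]3CC(O[Si](CC)(CC)CC)C(=C)[C@H](OCc4ccc(OC)cc4)[C@H](O[Si](CC)(CC)CC)[C@@H]12 | intermediate
23 | (1R,5S,6R,7S,8R,10R)-1,10-epoxy-5-hydroxy-3,6-bis(triethylsilyloxy)germacra-4(15),11(13)-dien-12,8-olide (C3 epimers) | C=C1C(=O)O[C@@H]2C[C@@]3(C)O[C@@H]3CC(O[Si](CC)(CC)CC)C(=C)[C@H](O)[C@H](O[Si](CC)(CC)CC)[C@@H]12 | intermediate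
24 | (Z)-2-methylbut-2-enoic acid (angelic acid) | C/C=C(/C)C(=O)O | starting material
25 | (Z)-2-methylbut-2-enoic 2,4,6-trichlorobenzoic anhydride | C/C=C(/C)C(=O)OC(=O)c1c(Cl)cc(Cl)cc1Cl | intermediate
26 | (1R,5S,6R,7S,8R,10R)-5-angeloyloxy-1,10-epoxy-3,6-bis(triethylsilyloxy)germacra-4(15),11(13)-dien-12,8-olide (C3 epimers) | C=C1C(=O)O[C@@H]2C[C@@]3(C)O[C@@H]3CC(O[Si](CC)(CC)CC)C(=C)[C@H](OC(=O)/C(C)=C\C)[C@H](O[Si](CC)(CC)CC)[C@@H]12 | intermediate
27 | (1R,5S,6R,7R,8R,10R)-5-angeloyloxy-1,10-epoxy-3,6-dihydroxygermacra-4(15),11(13)-dien-12,8-olide (C3 epimers) | C=C1C(=O)O[C@@H]2C[C@@]3(C)O[C@@H]3CC(O)C(=C)[C@H](OC(=O)/C(C)=C\C)[C@H](O)[C@@H]12 | intermediate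
28 | (1R,5S,6R,7R,8R,10R)-5-angeloyloxy-1,10-epoxy-6-hydroxy-3-oxogermacra-4(15),11(13)-dien-12,8-olide | C=C1C(=O)O[C@@H]2C[C@@]3(C)O[C@@H]3CC(=O)C(=C)[C@H](OC(=O)/C(C)=C\C)[C@H](O)[C@@H]12 | target

**Step count**
Total: 17 steps. Longest linear sequence: 14 steps (steps 1–5 and 9–17); steps 6–8 form the convergent branch.

**Steps most likely to fail, with fallbacks**

Step 13 (radical macrocyclisation). The ten-membered closure competes with pinacol dimerisation, with loss of the allylic C5 alkoxy group from the ketyl, with attack on the wrong butenolide face, and with translactonisation of the C6 alkoxide before silylation. The fallback sets out from 11 and 16 and comes back at 22. It makes the same C6–C7 bond by an intermolecular ketyl addition and closes the ring afterwards at C3–C4. Alcohol 16 is oxidised with Dess–Martin periodinane/NaHCO3 to (2R)-3-bromo-2-[(4-methoxybenzyl)oxy]but-3-enal F1. Aldehyde 11 is masked with HC(OMe)3/PPTS/MeOH as the dimethyl acetal F2. SmI2/HMPA in THF at −78 °C adds the ketyl of F1 to F2 anti to the C8 side chain, with the same acetate loss, to give the hydroxy α-methylene lactone F3. TESCl/imidazole gives its C6 triethylsilyl ether F4, and PPTS in wet acetone frees the C3 aldehyde F5. CrCl2/NiCl2 in DMSO at 2 mM closes the ten-membered ring to the macrocyclic C3 alcohol F6, TESCl/imidazole gives the bis-silyl ether F7, and Shi epoxidation of its C1=C10 olefin gives 22.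

Step 12 (α-alkoxy-β,γ-unsaturated aldehyde). Aldehyde 20 can epimerise at C5 or slip into conjugation under the amine base of the one-flask oxidation. The fallback sets out from 19 and comes back at 20. It is stepwise and amine-free: HF·pyridine buffered with pyridine (THF, 0 °C) removes only the primary silyl group to give the isolable primary alcohol F8, which Dess–Martin periodinane/NaHCO3 (CH2Cl2, 0 °C) oxidises to 20.

Step 15 (angeloylation). The C5 hydroxyl is hindered, and forcing conditions isomerise the angelate to the tiglate. The fallback sets out from 23 and comes back at 26. It builds the Z-enoate on the molecule instead of transferring it. Alcohol 23 is acylated with 2-[bis(2,2,2-trifluoroethoxy)phosphoryl]propanoic acid (DCC, DMAP) to the phosphonopropanoate ester F9. Still–Gennari olefination (KN(SiMe3)2, 18-crown-6, acetaldehyde, THF, −78 °C) then gives the Z-trisubstituted ester 26.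

**Further compounds**
F1 | step 13 | (2R)-3-bromo-2-[(4-methoxybenzyl)oxy]but-3-enal | C=C(Br)[C@H](OCc1ccc(OC)cc1)C=O
F2 | step 13 | {(5R)-5-[(2E)-5,5-dimethoxy-2-methylpent-2-en-1-yl]-2-oxo-2,5-dihydrofuran-3-yl}methyl acetate | COC(OC)C/C=C(C)/C[C@H]1OC(=O)C(COC(C)=O)=C1
F3 | step 13 | (4R,5R)-4-{(1R,2R)-3-bromo-1-hydroxy-2-[(4-methoxybenzyl)oxy]but-3-en-1-yl}-5-[(2E)-5,5-dimethoxy-2-methylpent-2-en-1-yl]-3-methylideneoxolan-2-one | C=C1C(=O)O[C@H](C/C(C)=C/CC(OC)OC)[C@H]1[C@@H](O)[C@@H](OCc2ccc(OC)cc2)C(Br)=C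
F4 | step 13 | C6 triethylsilyl ether of F3 | C=C1C(=O)O[C@H](C/C(C)=C/CC(OC)OC)[C@H]1[C@@H](O[Si](CC)(CC)CC)[C@@H](OCc2ccc(OC)cc2)C(Br)=C
F5 | step 13 | C3 aldehyde from F4 (acetal removed) | C=C1C(=O)O[C@H](C/C(C)=C/CC=O)[C@H]1[C@@H](O[Si](CC)(CC)CC)[C@@H](OCc2ccc(OC)cc2)C(Br)=C
F6 | step 13 | (1(10)E,5S,6R,7S,8R)-3-hydroxy-5-[(4-methoxybenzyl)oxy]-6-(triethylsilyloxy)germacra-1(10),4(15),11(13)-trien-12,8-olide (C3 epimers) | C=C1C(=O)O[C@@H]2C/C(C)=C/CC(O)C(=C)[C@H](OCc3ccc(OC)cc3)[C@H](O[Si](CC)(CC)CC)[C@@H]12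
F7 | step 13 | (1(10)E,5S,6R,7S,8R)-5-[(4-methoxybenzyl)oxy]-3,6-bis(triethylsilyloxy)germacra-1(10),4(15),11(13)-trien-12,8-olide (C3 epimers) | C=C1C(=O)O[C@@H]2C/C(C)=C/CC(O[Si](CC)(CC)CC)C(=C)[C@H](OCc3ccc(OC)cc3)[C@H](O[Si](CC)(CC)CC)[C@@H]12
F8 | step 12 | C6 primary alcohol of 19 (C3–OTES retained) | OC[C@@H](OCc1ccc(OC)cc1)C(=C)C(O[Si](CC)(CC)CC)C[C@H]2O[C@]2(C)C[C@H]3OC(=O)C(COC(C)=O)=C3
F9 | step 15 | C5 2-[bis(2,2,2-trifluoroethoxy)phosphoryl]propanoate of 23 | C=C1C(=O)O[C@@H]2C[C@@]3(C)O[C@@H]3CC(O[Si](CC)(CC)CC)C(=C)[C@H](OC(=O)C(C)P(=O)(OCC(F)(F)F)OCC(F)(F)F)[C@H](O[Si](CC)(CC)CC)[C@@H]12
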